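- I must say what holds most of the D at the end of larch and of oak, and how much E is left in larch. Possible steps: D and J give E or X with L, E or X and J give G with L, and two D give Q.

| flask | D | J | remark | time |
|---|---|---|---|---|
| summer | 0.010 M | 0.42 equiv | run made earlier |  |
| dawn | 0.010 M | 0.70 equiv | run made earlier |  |
| winter | 0.010 M | 1.4 equiv | run made earlier |  |
| larch | 0.010 M | 0.500 equiv |  | 15 h |
| oak | 0.010 M | 1.20 equiv |  | 15 h |

- summer (time / h: E / %, D / %): 0.667: 8.4, 74.3; 1.00: 7.6, 70.0; 2.00: 7.2, 64.5; 4.00: 3.4, 58.4; 8.00: 0.6, 50.6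
- dawn (time / h: E / %, D / %): 1.50: 9.8, 53.6; 3.00: 4.6, 47.9; 5.00: 1.7, 45.2; 6.00: 0, 43.9; 8.00: 0, 40.8
- winter (time / h: E / %, D / %): 0.667: 14.4, 43.0; 2.00: 6.2, 30.4; 4.00: 0.3, 22.9; 5.00: 0.2, 21.1; 8.00: 0.4, 18.4

(readings scatter by 0.5 percentage points)

- which of these holds the largest part of the D at the end of larch (D / E / X / G)
- which of these holds the largest part of the D at the end of oak (D / E / X / G)
- final E in larch, as a percentage of the D charged

- a species is counted by the D in it: one Q counts as two
- what may be going on: D + J <-> E + L; D + J -> X + L; J + E -> G + L; J + X -> G + L; 2 D -> Q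

- I work with f, the fraction of D left, c(D) over its charge. The J charged in summer, 0.42 equiv, is less than the part of its D that is gone by 8.00 h, 49.4%, so D also has a path without J, and if two D going together are what acts on D, the reciprocal of f grows linearly in time (a second-order law). From 4.00 h to 8.00 h in summer it grows by 0.0660 h⁻¹, the reciprocal growth s.
- Against this, dawn gives 0.0795 h⁻¹, but its D falls by 4.4 percentage points against 7.8 points in summer, so the scatter weighs more there and I keep s.
- Interpolating the last readings of summer and dawn, larch has f of 47.8% at 8.00 h, and s takes it to 39.2% at 15 h. My doubt is X, which nobody read: it must take that much out of 0.500 equiv of J to top D, and the way on to G spends J too, so I say D, weakly.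
- For oak, interpolating the last readings of dawn and winter gives f of 24.8% at 8.00 h, and s takes it to 22.3% at 15 h. If J is spent, one G per two J puts G at 42.3% or more and X at 35.5% or less, so I say G, though J left over would lower that bound.
- E reads 0.6% at the end of summer and 0% at the end of dawn, so I put it near zero in larch.
- The forecast says D for larch, G for oak and 0.1% of E, and it too argues that “some J-free loss must exist”.

    D + J ⇌ E + L (K = 0.350, k = 0.0150 L mol⁻¹ s⁻¹)
    D + J → X + L (k = 0.0250 L mol⁻¹ s⁻¹)
    J + E → G + L (k = 0.00780 L mol⁻¹ s⁻¹)
    J + X → G + L (k = 0.0410 L mol⁻¹ s⁻¹)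
    2 D → Q (k = 8.10 × 10⁻⁴ L mol⁻¹ s⁻¹)

- Larch ends with D at 40.1%, X 22.8%, G 13.6% and E 0.0248%, oak with G at 49.8%, so the forecast stands, and larch stopped as early as 3.01 h has its E 5 points away from that value. In larch D + J into X + L uses D 4.4 times as fast as two D into Q at 0.738 h, but with J, the limiting reagent, at 1.64% of its charge at 7.50 h, s takes D from 48.7% to 39.2% at 15 h, where the flask has 40.1%. In oak, with J at 1.48%, s takes D from 24.8% at 7.50 h to 22.1%, and the flask has 21.9%.

All runs come from a simulation for an exercise; the scatter is artificial.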